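## The problem

The target is a 3,8''-linked biflavanone: C3 of unit 1, a 2,3-trans chroman-4-one with the catechol ring B, is bonded to C8'' of unit 2, a naringenin-type chromanone, so the central bond joins an sp3 stereocentre to an arene carbon flanked by two oxygen-bearing carbons. Three stereocentres must be set: C2 (R) and C3 (S) in unit 1 and C2'' (S) in unit 2. C2 can control C3, because C3 is an α-aryl ketone carbon that equilibrates to the trans arrangement, but C2'' lies four bonds from C3 across the flat ring A of unit 2 and cannot be relied on to bias C2 and C3. On the phloroglucinol-type ring A of unit 2 the positions 6'' and 8'' differ only in which neighbouring oxygen is the ring oxygen, so any substitution of a preformed arene has to choose between them. Both chromanone rings open under base by retro-oxa-Michael reaction, which scrambles C2 and C2'', and the C2–O1 and C2''–O1'' bonds are benzylic ethers para to an oxygen that can ionise under strong acid, so the seven phenols must be freed last and under neutral conditions. The feature that opens the structure is that C8'' is the neighbour of C8a'', the carbon bearing the ring oxygen O1'': the C4a''=C8a'' bond of ring A is also the enol-ether double bond of a 2-aryl-2,3-dihydropyran-4-one, electrophilic at C8a'' and nucleophilic at C4a''. Carbons C5'' to C8'', with their two oxygens and the C8'' substituent, can then come from one four-carbon unit of matching polarity, and no choice between 6'' and 8'' arises.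

## Retrosynthesis

**Target 24 to hexabenzyl ether 23.** Six O–benzyl bonds are cut. Benzyl is chosen because hydrogenolysis needs neither acid nor base. The 5''-hydroxyl is carried free from step 5 onward: it is hydrogen-bonded to C4''=O and inert, and benzylating it would need a base that opens the chromanone. The forward step must leave the benzylic C2–O1 and C2''–O1'' bonds intact.

**23 to deoxybenzoin 20 and aldehyde 21.** The bonds C2–C3 and O1–C2 are cut, so that both go to the carbon of a commercial aldehyde. A cut at C3–C8'' would ask for arylation of a flavanone enolate by a hindered aryl electrophile, and a cut at O1–C8a for substitution on an electron-rich ring; neither has a good forward reaction. The precursor has one ring and two stereocentres fewer. The forward reaction is a condensation to chalcone 22 and an oxa-Michael closure. The closure is reversible under the conditions that bring it about, so C3 settles trans to C2. For the same reason no kinetic preference between the (2R,3S) and the (2S,3R) arrangement could be held, and the remote C2'' centre offers none. The plan therefore accepts that both trans arrangements arise. Because C2'' is fixed they are diastereomers: 23 is taken by chromatography and the rest is returned to the equilibrium through 22. The conditions must be mild enough that unit 2 stays closed.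

**20 to ketone 19, then to acid 16 and arene 17.** The aryl ketone bond C4–C4a is cut. The symmetric tribenzyl ether 17 has three equivalent positions, so no regiochemistry arises, and it is nucleophilic enough to be acylated by a mixed trifluoroacetic anhydride at room temperature. The ortho-hydroxyl needed for ring closure is then freed from 19 by chelation-controlled loss of one benzyl group. Direct Fries-type acylation of a free phenol is one step shorter but needs a stronger Lewis acid and heat, which endanger the benzyl ethers and C2''; it is kept as a fallback.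

**16 to aldehyde 15, allyl compound 13 and diol 12.** These are functional-group changes. The acetic acid side chain comes from an allyl group by alkene cleavage and oxidation. The 7''-hydroxyl is benzylated under Mitsunobu conditions, without base. Allyl is chosen for C8'' because it is inert to silyl triflate and to enol-ether chemistry and is two oxidations from the acid.

**12 to bromopyranone 5 and diene 8 (key disconnection).** The bonds C8''–C8a'' and C4a''–C5'' are cut and ring A of unit 2 disappears. The neighbouring cut, C8''–allyl on a finished 5,7-dihydroxyflavanone, leads to mixtures of 6- and 8-substitution. Here polarity decides: the nucleophilic diene terminus meets C8a'' and the acyl carbon meets C4a''. The precursors are a monocyclic enantiopure pyranone and an acyclic diene. The forward reaction must add at C8a'', acylate C4a'', lose HBr and not the ring oxygen, and leave C2'' alone.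

**5 to pyranone 4, then to aldehyde 1 and diene 2; 8 to silyl enol ether 7 and ketoester 6.** Bromine is placed at the nucleophilic α-carbon of the vinylogous ester 4. The bonds C2''–C3'' and O1''–C8a'' of 4 are cut back to 1 and 2; the forward catalytic asymmetric hetero-Diels–Alder reaction is the only step that has to create C2''. Diene 8 comes from 6 by two silylations.

## Roads not taken

Alternative 1: Ring A of unit 1 is unfolded to a 4-hydroxy-2-pyrone, A2, that carries the α-aryl enone side chain. In the forward key step Mg(OMe)2 opens the lactone, and the side-chain methylene carbon (future C4a) condenses onto the former lactone carbonyl carbon (future C8a). This Claisen closure releases the trihydroxy α-aryl chalcone A1.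
- Merits: the ring-forming type is precedented and biomimetic, so in this respect the road is better than the chosen plan, whose step 5 is new. No stereocentre is present, so the base does no harm. A1 has the three ring A hydroxyls free and is one oxa-Michael closure from unit 1.
- Weak points: nothing in A1 is stereodefined, and all three centres would come from two oxa-Michael closures with no handle on C2''. Ring C of unit 2 must still be built by C-acylation of the allyloxy-bis(benzyloxy)phenyl ring, which must pick the carbon next to the allyloxy group over the one between the benzyloxy groups, so the 6''/8'' question returns. The making of A2 needs a hindered C-acylation.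
- Against it the chosen plan sets regiochemistry fixed by polarity and a C2'' centre from asymmetric catalysis at the start.

Alternative 2: Ring C of unit 1 is cut at C2–C3 and O1–C8a. In the forward key step aldehyde 21, activated by a chiral Ti(OiPr)4–binaphthol catalyst, reacts with the aryl-bearing silyloxy diene A4 in a hetero-Diels–Alder reaction; loss of methanol gives the 2,3-diaryl-2,3-dihydropyran-4-one A3.
- Merits: C2 and C3 are set together under catalyst control. This is the pair that the chosen plan can only sort by separation and recycling, so here this road is better.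
- Weak points: A4 carries a 2,6-dioxygenated aryl group on its reacting terminus, so the cycloaddition should be slow and its asymmetric version is poorly supported. After A3, ring A of unit 1 must still be grown on the pyranone by the same kind of unprecedented benzannulation as step 5, now beside an epimerisable C3. Ring C of unit 2 must then be closed by an oxa-Michael reaction that leaves C2'' uncontrolled.
- The road trades control of C2'' for control of C2 and C3 and needs two hard steps where the chosen plan needs one. The chosen plan also takes ring A of unit 1 from the symmetric arene 17 without any regiochemical question.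

Alternative 3: The bond C4''–C4a'' of unit 2 is cut. In the forward key step the 3-aryloxy-3-arylpropanoic acid A6, which already holds all of unit 1, is activated as a mixed anhydride and acylates the only ortho carbon within reach. This closes the chromanone of unit 2 and gives the hexabenzyl ether acetate A5.
- Merits: the ring closure has precedent, its regiochemistry is enforced by the tether, all three stereocentres can be set before it, and the route is convergent. On these counts it is as good as or better than the chosen plan.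
- Weak points: A6 needs an aryl alkyl ether between a phenol flanked by the bulky C3 substituent and a secondary benzylic carbon, formed with inversion. β-Aryloxy acids lose the phenol by elimination when activated. The acetate that damps benzylic ionisation needs a further deprotection in the presence of base-sensitive flavanones.
- Against it the chosen plan sets a route with no hindered etherification and no elimination-prone acid, and a single neutral deprotection.

Key step: step 5

Assumption: the (S)-configured octahydrobinaphthol complex of tetravalent titanium is taken to give the (S)-pyranone 4; if the sense of induction is the opposite, the (R)-ligand is used and nothing else changes.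

Assumption: stereocentres that vanish in the next event (C8'', C8a'', C4a'' in 9 and 10; the carbinol carbon of 14) and double-bond geometries that are lost (7, C1=C2 of 8, 22) are left undefined.

## Steps

Step 1
Reactants: 1 4-(benzyloxy)benzaldehyde; 2 (E)-1-methoxy-3-(trimethylsilyloxy)buta-1,3-diene
Product: 4 (2S)-2-[4-(benzyloxy)phenyl]-2,3-dihydro-4H-pyran-4-one, via aldol adduct silyl ether 3 (not isolated)
Conditions: Ti(OiPr)4 (20 mol %), (S)-5,5',6,6',7,7',8,8'-octahydro-1,1'-bi-2-naphthol (22 mol %), 4 Å MS, toluene, 0 °C; then CF3CO2H, CH2Cl2, 0 °C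
Reagents that add atoms: none
Why: Catalytic asymmetric hetero-Diels–Alder reaction in its Mukaiyama-aldol form: the chiral titanium complex binds aldehyde 1 and the diene terminus adds to one face, which sets C2'' under catalyst control. Acid then closes 3 by conjugate addition of the oxygen and loss of methanol, without touching the stereocentre.

Step 2
Reactants: 4 (2S)-2-[4-(benzyloxy)phenyl]-2,3-dihydro-4H-pyran-4-one
Product: 5 (2S)-2-[4-(benzyloxy)phenyl]-5-bromo-2,3-dihydro-4H-pyran-4-one
Conditions: N-bromosuccinimide (1.05 equiv), CH2Cl2, 0 °C to rt, dark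
Reagents that add atoms: N-bromosuccinimide, O=C1CCC(=O)N1Br
Why: Electrophilic α-bromination of a vinylogous ester: C5 is the nucleophilic enol-ether carbon, and loss of the C5 proton restores the enone. The alkoxyphenyl ring is far less nucleophilic than the enol ether at this temperature.

Step 3
Reactants: 6 methyl 3-oxohept-6-enoate
Product: 7 methyl 3-(trimethylsilyloxy)hepta-2,6-dienoate
Conditions: Me3SiCl, Et3N, toluene, rt
Reagents that add atoms: chlorotrimethylsilane, C[Si](C)(C)Cl
Why: O-Silylation of the enol of a β-ketoester, the standard first stage in the making of 1,3-bis(silyloxy)dienes.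

Step 4
Reactants: 7 methyl 3-(trimethylsilyloxy)hepta-2,6-dienoate
Product: 8 (3Z)-1-methoxy-1,3-bis(trimethylsilyloxy)hepta-1,3,6-triene
Conditions: LiN(iPr)2, THF, −78 °C; Me3SiCl, −78 °C to rt; salts and solvent removed under argon
Reagents that add atoms: chlorotrimethylsilane, C[Si](C)(C)Cl
Why: γ-Deprotonation of the silyloxy enoate and O-silylation of the extended enolate give the bis(silyloxy)diene. It is sensitive to moisture and is used at once.

Step 5
Reactants: 5 (2S)-2-[4-(benzyloxy)phenyl]-5-bromo-2,3-dihydro-4H-pyran-4-one; 8 (3Z)-1-methoxy-1,3-bis(trimethylsilyloxy)hepta-1,3,6-triene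
Product: 12 (2S)-8-allyl-2-[4-(benzyloxy)phenyl]-5,7-dihydroxychroman-4-one, via Mukaiyama–Michael adduct 9 (not isolated), via ring-closed bromo-dione 10 (not isolated), via bis(trimethylsilyl) ether 11 (not isolated)
Conditions: Me3SiOTf (1.5 equiv), CH2Cl2, −78 °C; 8 (1.5 equiv), −78 to 0 °C; 2,6-lutidine (4 equiv), 0 °C to rt; 1 M HCl, THF, rt
Reagents that add atoms: none
Why: Proposed new method: Me3SiOTf silylates the carbonyl oxygen of 5 and so makes C8a'' (pyranone C6) an oxocarbenium-type carbon, to which the allyl-bearing terminus of 8 adds (vinylogous Mukaiyama–Michael reaction) to give 9, a silyl enol ether whose masked C4'' cannot serve as an aldol acceptor. Silyl triflate on the enoate carbonyl of 9 regenerates the oxygen-stabilised cation at the former ketene-acetal carbon, and the C4a'' enol ether attacks it in a 6-(enolexo)-exo-trig, Claisen-type closure; loss of Me3SiOMe gives 10, so that C8''–C8a'' and C4a''–C5'' are the two new ring bonds. 2,6-Lutidine with the silyl triflate then enolises 10 towards C8'' and removes HBr across C4a''–C8a''; the ring aromatises to 11 and dilute acid frees the phenols of 12. The closest known reactions are the Me3SiOTf-mediated conjugate addition of 1,3-bis(silyloxy)dienes to chromones and the Diels–Alder reaction and aromatisation of 1-alkoxy-1,3-bis(silyloxy)dienes with bromoquinones, which makes the same two bonds and loses HBr and methanol in the same way; neither has been shown on a 5-halo-2,3-dihydropyran-4-one. No stereocentre is created in 12: the centres at C8'', C8a'' and C4a'' of 9 and 10 vanish on aromatisation, and C2'' is a spectator. Three selectivities are needed: the regiochemistry follows from polarity (the nucleophilic diene terminus can only meet C8a'', the acyl carbon only C4a''); closure at C4a'' and not aldol closure onto C4'' is secured by keeping everything silylated and aprotic until the ring exists; loss of bromide in preference to the ring oxygen O1'' is secured by the absence of a free enolate beside C8a'' and by the irreversibility of HBr loss, the bromine at C4a'' supplying the oxidation level of the arene.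

Step 6
Reactants: 12 (2S)-8-allyl-2-[4-(benzyloxy)phenyl]-5,7-dihydroxychroman-4-one
Product: 13 (2S)-8-allyl-7-(benzyloxy)-2-[4-(benzyloxy)phenyl]-5-hydroxychroman-4-one
Conditions: BnOH (1.1 equiv), PPh3, diisopropyl azodicarboxylate, THF, 0 °C to rt
Reagents that add atoms: benzyl alcohol, OCc1ccccc1
Why: Mitsunobu etherification: the acidic, non-chelated 7''-hydroxyl is the pronucleophile, while the 5''-hydroxyl, hydrogen-bonded to C4''=O, stays free. No base able to open the chromanone is present, so C2'' is safe.

Step 7
Reactants: 13 (2S)-8-allyl-7-(benzyloxy)-2-[4-(benzyloxy)phenyl]-5-hydroxychroman-4-one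
Product: 15 2-[(2S)-7-(benzyloxy)-2-[4-(benzyloxy)phenyl]-5-hydroxy-4-oxochroman-8-yl]acetaldehyde, via vicinal diol 14 (not isolated)
Conditions: OsO4 (2 mol %), NaIO4 (4 equiv), 2,6-lutidine, dioxane/H2O 3:1, rt
Reagents that add atoms: osmium tetroxide, O=[Os](=O)(=O)=O (oxygen carrier); sodium periodate, [Na+].[O-]I(=O)(=O)=O (terminal oxidant)
Why: Lemieux–Johnson cleavage: catalytic dihydroxylation of the terminal alkene to 14 and periodate scission give the arylacetaldehyde. The buffered medium leaves the benzyl ethers and the chelated phenol alone.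

Step 8
Reactants: 15 2-[(2S)-7-(benzyloxy)-2-[4-(benzyloxy)phenyl]-5-hydroxy-4-oxochroman-8-yl]acetaldehyde
Product: 16 2-[(2S)-7-(benzyloxy)-2-[4-(benzyloxy)phenyl]-5-hydroxy-4-oxochroman-8-yl]acetic acid
Conditions: NaClO2, NaH2PO4, 2-methyl-2-butene (excess), t-BuOH/THF/H2O, 0 °C to rt
Reagents that add atoms: sodium chlorite, [Na+].[O-]Cl=O
Why: Pinnick oxidation of the aldehyde to the acid. The alkene scavenger removes hypochlorite before it can chlorinate C6''.

Step 9
Reactants: 16 2-[(2S)-7-(benzyloxy)-2-[4-(benzyloxy)phenyl]-5-hydroxy-4-oxochroman-8-yl]acetic acid; 17 1,3,5-tris(benzyloxy)benzene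
Product: 19 2-[(2S)-7-(benzyloxy)-2-[4-(benzyloxy)phenyl]-5-hydroxy-4-oxochroman-8-yl]-1-[2,4,6-tris(benzyloxy)phenyl]ethan-1-one, via mixed trifluoroacetic anhydride 18 (not isolated)
Conditions: (CF3CO)2O (1.5 equiv), CH2Cl2, 0 °C; 17 (2 equiv), 0 °C to rt; aq. NaHCO3/MeOH
Reagents that add atoms: none
Why: Friedel–Crafts acylation through the mixed trifluoroacetic anhydride: the three equivalent positions of the very electron-rich 17 react at room temperature without a metal Lewis acid, so the benzyl ethers and the C2''–O1'' bond are not stressed. A trifluoroacetate formed at the 5''-hydroxyl is cleaved in the work-up.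

Step 10
Reactants: 19 2-[(2S)-7-(benzyloxy)-2-[4-(benzyloxy)phenyl]-5-hydroxy-4-oxochroman-8-yl]-1-[2,4,6-tris(benzyloxy)phenyl]ethan-1-one
Product: 20 1-[2,4-bis(benzyloxy)-6-hydroxyphenyl]-2-[(2S)-7-(benzyloxy)-2-[4-(benzyloxy)phenyl]-5-hydroxy-4-oxochroman-8-yl]ethan-1-one
Conditions: BCl3 (2.2 equiv), CH2Cl2, −78 °C, 30 min; then H2O
Reagents that add atoms: none
Why: Chelation-controlled ether cleavage: BCl3 bound to the new aryl ketone removes one flanking benzyl group as benzyl chloride, and the boron chelate that results shields the second ortho ether. Benzyl ethers not next to a carbonyl react much more slowly at this temperature.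

Step 11
Reactants: 20 1-[2,4-bis(benzyloxy)-6-hydroxyphenyl]-2-[(2S)-7-(benzyloxy)-2-[4-(benzyloxy)phenyl]-5-hydroxy-4-oxochroman-8-yl]ethan-1-one; 21 3,4-bis(benzyloxy)benzaldehyde
Product: 23 (2R,3S)-5,7-bis(benzyloxy)-3-[(2S)-7-(benzyloxy)-2-[4-(benzyloxy)phenyl]-5-hydroxy-4-oxochroman-8-yl]-2-[3,4-bis(benzyloxy)phenyl]chroman-4-one, via α-aryl chalcone 22 (not isolated)
Conditions: piperidine (0.3 equiv), AcOH (0.3 equiv), 4 Å MS, toluene, 80 °C; then chromatography
Reagents that add atoms: none
Why: Knoevenagel condensation of the deoxybenzoin methylene with 21 gives chalcone 22, whose ortho-phenol closes ring C by 6-endo-trig oxa-Michael addition; C3 equilibrates as an α-aryl ketone carbon, so the 2,3-trans arrangement results under thermodynamic control by C2. The remote C2'' centre is not expected to bias the two faces of 22, so both trans arrangements should arise; as C2'' is fixed they are diastereomers, 23 is isolated by chromatography and the remainder is returned to the same conditions, which re-equilibrate it through 22. The buffered amine is chosen because the C3'' hydrogens of unit 2 are far less acidic than the α-aryl position of unit 1, so unit 2 should stay closed.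

Step 12
Reactants: 23 (2R,3S)-5,7-bis(benzyloxy)-3-[(2S)-7-(benzyloxy)-2-[4-(benzyloxy)phenyl]-5-hydroxy-4-oxochroman-8-yl]-2-[3,4-bis(benzyloxy)phenyl]chroman-4-one
Product: 24 (2R,3S)-2-(3,4-dihydroxyphenyl)-3-[(2S)-5,7-dihydroxy-2-(4-hydroxyphenyl)-4-oxochroman-8-yl]-5,7-dihydroxychroman-4-one
Conditions: H2 (1 atm), 10% Pd/C, EtOAc/MeOH, rt
Reagents that add atoms: none
Why: Hydrogenolysis of the six aryl benzyl ethers under neutral conditions. With no acid or base present, C2, C3 and C2'' should keep their configuration.

## Compound list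

1 | 4-(benzyloxy)benzaldehyde | O=Cc1ccc(OCc2ccccc2)cc1 | starting material
2 | (E)-1-methoxy-3-(trimethylsilyloxy)buta-1,3-diene | CO/C=C/C(=C)O[Si](C)(C)C | starting material
3 | (1E,5S)-5-[4-(benzyloxy)phenyl]-1-methoxy-5-(trimethylsilyloxy)pent-1-en-3-one | CO/C=C/C(=O)C[C@@H](c1ccc(OCc2ccccc2)cc1)O[Si](C)(C)C | intermediate (not isolated)
4 | (2S)-2-[4-(benzyloxy)phenyl]-2,3-dihydro-4H-pyran-4-one | O=C1C[C@@H](c2ccc(OCc3ccccc3)cc2)OC=C1 | intermediate
5 | (2S)-2-[4-(benzyloxy)phenyl]-5-bromo-2,3-dihydro-4H-pyran-4-one | O=C1C[C@@H](c2ccc(OCc3ccccc3)cc2)OC=C1Br | intermediate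
6 | methyl 3-oxohept-6-enoate | COC(=O)CC(=O)CCC=C | starting material
7 | methyl 3-(trimethylsilyloxy)hepta-2,6-dienoate (C2=C3 geometry undefined) | COC(=O)C=C(O[Si](C)(C)C)CCC=C | intermediate
8 | (3Z)-1-methoxy-1,3-bis(trimethylsilyloxy)hepta-1,3,6-triene (C1=C2 geometry undefined) | COC(O[Si](C)(C)C)=C/C(O[Si](C)(C)C)=C/CC=C | intermediate
9 | methyl 4-[(2S)-2-[4-(benzyloxy)phenyl]-5-bromo-4-(trimethylsilyloxy)-3,6-dihydro-2H-pyran-6-yl]-3-(trimethylsilyloxy)hepta-2,6-dienoate (new centres undefined) | COC(=O)C=C(O[Si](C)(C)C)C(CC=C)C1O[C@H](c2ccc(OCc3ccccc3)cc2)CC(O[Si](C)(C)C)=C1Br | intermediate (not isolated)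
10 | (2S)-8-allyl-2-[4-(benzyloxy)phenyl]-4a-bromo-7-(trimethylsilyloxy)-2,3,8,8a-tetrahydro-4H-chromene-4,5(4aH)-dione (centres at C4a, C8, C8a undefined) | O=C1C[C@@H](c2ccc(OCc3ccccc3)cc2)OC2C(CC=C)C(O[Si](C)(C)C)=CC(=O)C12Br | intermediate (not isolated)
11 | (2S)-8-allyl-2-[4-(benzyloxy)phenyl]-5,7-bis(trimethylsilyloxy)chroman-4-one | O=C1C[C@@H](c2ccc(OCc3ccccc3)cc2)Oc2c1c(O[Si](C)(C)C)cc(O[Si](C)(C)C)c2CC=C | intermediate (not isolated)
12 | (2S)-8-allyl-2-[4-(benzyloxy)phenyl]-5,7-dihydroxychroman-4-one | O=C1C[C@@H](c2ccc(OCc3ccccc3)cc2)Oc2c1c(O)cc(O)c2CC=C | intermediate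
13 | (2S)-8-allyl-7-(benzyloxy)-2-[4-(benzyloxy)phenyl]-5-hydroxychroman-4-one | O=C1C[C@@H](c2ccc(OCc3ccccc3)cc2)Oc2c1c(O)cc(OCc1ccccc1)c2CC=C | intermediate
14 | (2S)-7-(benzyloxy)-2-[4-(benzyloxy)phenyl]-8-(2,3-dihydroxypropyl)-5-hydroxychroman-4-one (carbinol centre undefined) | O=C1C[C@@H](c2ccc(OCc3ccccc3)cc2)Oc2c1c(O)cc(OCc1ccccc1)c2CC(O)CO | intermediate (not isolated)
15 | 2-[(2S)-7-(benzyloxy)-2-[4-(benzyloxy)phenyl]-5-hydroxy-4-oxochroman-8-yl]acetaldehyde | O=C1C[C@@H](c2ccc(OCc3ccccc3)cc2)Oc2c1c(O)cc(OCc1ccccc1)c2CC=O | intermediate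
16 | 2-[(2S)-7-(benzyloxy)-2-[4-(benzyloxy)phenyl]-5-hydroxy-4-oxochroman-8-yl]acetic acid | O=C1C[C@@H](c2ccc(OCc3ccccc3)cc2)Oc2c1c(O)cc(OCc1ccccc1)c2CC(=O)O | intermediate
17 | 1,3,5-tris(benzyloxy)benzene | c1ccc(COc2cc(OCc3ccccc3)cc(OCc3ccccc3)c2)cc1 | starting material
18 | mixed anhydride of 16 and trifluoroacetic acid | O=C1C[C@@H](c2ccc(OCc3ccccc3)cc2)Oc2c1c(O)cc(OCc1ccccc1)c2CC(=O)OC(=O)C(F)(F)F | intermediate (not isolated)
19 | 2-[(2S)-7-(benzyloxy)-2-[4-(benzyloxy)phenyl]-5-hydroxy-4-oxochroman-8-yl]-1-[2,4,6-tris(benzyloxy)phenyl]ethan-1-one | O=C1C[C@@H](c2ccc(OCc3ccccc3)cc2)Oc2c1c(O)cc(OCc1ccccc1)c2CC(=O)c1c(OCc2ccccc2)cc(OCc2ccccc2)cc1OCc1ccccc1 | intermediate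
20 | 1-[2,4-bis(benzyloxy)-6-hydroxyphenyl]-2-[(2S)-7-(benzyloxy)-2-[4-(benzyloxy)phenyl]-5-hydroxy-4-oxochroman-8-yl]ethan-1-one | O=C1C[C@@H](c2ccc(OCc3ccccc3)cc2)Oc2c1c(O)cc(OCc1ccccc1)c2CC(=O)c1c(O)cc(OCc2ccccc2)cc1OCc1ccccc1 | intermediate
21 | 3,4-bis(benzyloxy)benzaldehyde | O=Cc1ccc(OCc2ccccc2)c(OCc2ccccc2)c1 | starting material
22 | 1-[2,4-bis(benzyloxy)-6-hydroxyphenyl]-2-[(2S)-7-(benzyloxy)-2-[4-(benzyloxy)phenyl]-5-hydroxy-4-oxochroman-8-yl]-3-[3,4-bis(benzyloxy)phenyl]prop-2-en-1-one (alkene geometry undefined) | O=C1C[C@@H](c2ccc(OCc3ccccc3)cc2)Oc2c1c(O)cc(OCc1ccccc1)c2C(=Cc1ccc(OCc2ccccc2)c(OCc2ccccc2)c1)C(=O)c1c(O)cc(OCc2ccccc2)cc1OCc1ccccc1 | intermediate (not isolated)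
23 | (2R,3S)-5,7-bis(benzyloxy)-3-[(2S)-7-(benzyloxy)-2-[4-(benzyloxy)phenyl]-5-hydroxy-4-oxochroman-8-yl]-2-[3,4-bis(benzyloxy)phenyl]chroman-4-one | O=C1C[C@@H](c2ccc(OCc3ccccc3)cc2)Oc2c1c(O)cc(OCc1ccccc1)c2[C@@H]1C(=O)c2c(OCc3ccccc3)cc(OCc3ccccc3)cc2O[C@H]1c1ccc(OCc2ccccc2)c(OCc2ccccc2)c1 | intermediate
24 | (2R,3S)-2-(3,4-dihydroxyphenyl)-3-[(2S)-5,7-dihydroxy-2-(4-hydroxyphenyl)-4-oxochroman-8-yl]-5,7-dihydroxychroman-4-one | O=C1C[C@@H](c2ccc(O)cc2)Oc2c1c(O)cc(O)c2[C@@H]1C(=O)c2c(O)cc(O)cc2O[C@H]1c1ccc(O)c(O)c1 | target

## Step count and weakest steps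

Total: 12 steps. Longest linear sequence: 10 steps (1, 2, 5 to 12; the diene branch 3, 4, 5 to 12 is equally long).

**Step 5 (key step, new method).** The most likely failure is that the sequence stalls after the conjugate addition: desilylation of the cation in 9 may outrun ring closure, and on work-up the open-chain ketoester could then close by aldol reaction onto C4'' or lose the ring oxygen by β-elimination. A second risk is partial loss of configuration at C2'' through reversible ionisation of the benzylic C2''–O1'' bond while the pyranone is silylated.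

The fallback uses known chemistry and places the allyl group before the pyranone ring exists. It sets out from 17 and comes back at 13. Acetylation of 17 (AcOH, (CF3CO)2O) should give 1-[2,4,6-tris(benzyloxy)phenyl]ethan-1-one F1, and BCl3 at −78 °C should free one ortho-hydroxyl to give 1-[2,4-bis(benzyloxy)-6-hydroxyphenyl]ethan-1-one F2. Allyl bromide and K2CO3 should give 1-[2-(allyloxy)-4,6-bis(benzyloxy)phenyl]ethan-1-one F3. Thermal Claisen rearrangement (N,N-diethylaniline, 190 °C) can only reach the one free ortho carbon and should give 1-[3-allyl-4,6-bis(benzyloxy)-2-hydroxyphenyl]ethan-1-one F4. Me2NCH(OMe)2 should give (E)-1-[3-allyl-4,6-bis(benzyloxy)-2-hydroxyphenyl]-3-(dimethylamino)prop-2-en-1-one F5, which acid closes to 8-allyl-5,7-bis(benzyloxy)-4H-chromen-4-one F6. Asymmetric 1,4-addition of 4-(benzyloxy)phenylboronic acid, catalysed by [Rh(OH)(cod)]2 (cod = cycloocta-1,5-diene) and a chiral bisphosphine, should give (2S)-8-allyl-5,7-bis(benzyloxy)-2-[4-(benzyloxy)phenyl]chroman-4-one F7. Chelation-controlled removal of the 5-O-benzyl group with BCl3 at −78 °C then returns the material to the route at 13.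

**Step 11.** Two things may go wrong. The closure has no facial control from the remote C2'' centre, so the step depends on a clean chromatographic separation of the two trans arrangements and on recycling. The methylene of 20 is also flanked by two ortho-disubstituted aryl groups, so condensation may be slow, and the heat and amine then needed could start retro-oxa-Michael opening of unit 2 and erode C2''.

The fallback sets out from 20 and 21 and comes back at 23. LiN(SiMe3)2 (3 equiv, THF, −78 °C) should deprotonate the two phenols and then the more acidic α-aryl methylene, and addition to 21 gives the aldol 1-[2,4-bis(benzyloxy)-6-hydroxyphenyl]-2-[(2S)-7-(benzyloxy)-2-[4-(benzyloxy)phenyl]-5-hydroxy-4-oxochroman-8-yl]-3-[3,4-bis(benzyloxy)phenyl]-3-hydroxypropan-1-one F8. Intramolecular Mitsunobu etherification (PPh3, diisopropyl azodicarboxylate, 0 °C) closes ring C, and a trace of Et3N settles C3 trans. Chromatography then separates 23 from (2S,3R)-5,7-bis(benzyloxy)-3-[(2S)-7-(benzyloxy)-2-[4-(benzyloxy)phenyl]-5-hydroxy-4-oxochroman-8-yl]-2-[3,4-bis(benzyloxy)phenyl]chroman-4-one F9. F9 is returned to 23 by a brief treatment with piperidinium acetate, which re-equilibrates the closed chromanone through 22. The open deoxybenzoin is never heated with amine.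

**Step 9.** The activated acid may lose carbon monoxide, because the benzyl cation left behind is stabilised by three oxygens. Acylation of the substrate's own phenol or rings may also compete with attack by 17.

The fallback sets out from 16 and comes back at 20, so that step 10 is not needed. Steglich esterification with 3,5-bis(benzyloxy)phenol (carbodiimide, 4-dimethylaminopyridine) should give 3,5-bis(benzyloxy)phenyl 2-[(2S)-7-(benzyloxy)-2-[4-(benzyloxy)phenyl]-5-hydroxy-4-oxochroman-8-yl]acetate F10. Fries rearrangement with BF3·OEt2 then moves the acyl group to the ortho carbon.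

**Step 12.** Cleavage of six benzyl ethers may be slow, and long exposure could lead to hydrogenolytic opening of the benzylic C2–O1 and C2''–O1'' bonds.

The fallback sets out from 23 and ends at 24. The ethers are cleaved without hydrogen by BCl3 and pentamethylbenzene in CH2Cl2 at −78 °C, the arene trapping the benzyl cations. This fallback makes no new compound (F0).

## Further compounds

F1 | step 5 | 1-[2,4,6-tris(benzyloxy)phenyl]ethan-1-one | CC(=O)c1c(OCc2ccccc2)cc(OCc2ccccc2)cc1OCc1ccccc1
F2 | step 5 | 1-[2,4-bis(benzyloxy)-6-hydroxyphenyl]ethan-1-one | CC(=O)c1c(O)cc(OCc2ccccc2)cc1OCc1ccccc1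
F3 | step 5 | 1-[2-(allyloxy)-4,6-bis(benzyloxy)phenyl]ethan-1-one | CC(=O)c1c(OCC=C)cc(OCc2ccccc2)cc1OCc1ccccc1
F4 | step 5 | 1-[3-allyl-4,6-bis(benzyloxy)-2-hydroxyphenyl]ethan-1-one | CC(=O)c1c(O)c(CC=C)c(OCc2ccccc2)cc1OCc1ccccc1
F5 | step 5 | (E)-1-[3-allyl-4,6-bis(benzyloxy)-2-hydroxyphenyl]-3-(dimethylamino)prop-2-en-1-one | CN(C)/C=C/C(=O)c1c(O)c(CC=C)c(OCc2ccccc2)cc1OCc1ccccc1
F6 | step 5 | 8-allyl-5,7-bis(benzyloxy)-4H-chromen-4-one | O=c1ccoc2c(CC=C)c(OCc3ccccc3)cc(OCc3ccccc3)c12
F7 | step 5 | (2S)-8-allyl-5,7-bis(benzyloxy)-2-[4-(benzyloxy)phenyl]chroman-4-one | O=C1C[C@@H](c2ccc(OCc3ccccc3)cc2)Oc2c1c(OCc1ccccc1)cc(OCc1ccccc1)c2CC=C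
F8 | step 11 | 1-[2,4-bis(benzyloxy)-6-hydroxyphenyl]-2-[(2S)-7-(benzyloxy)-2-[4-(benzyloxy)phenyl]-5-hydroxy-4-oxochroman-8-yl]-3-[3,4-bis(benzyloxy)phenyl]-3-hydroxypropan-1-one (new centres undefined) | O=C1C[C@@H](c2ccc(OCc3ccccc3)cc2)Oc2c1c(O)cc(OCc1ccccc1)c2C(C(O)c1ccc(OCc2ccccc2)c(OCc2ccccc2)c1)C(=O)c1c(O)cc(OCc2ccccc2)cc1OCc1ccccc1
F9 | step 11 | (2S,3R)-5,7-bis(benzyloxy)-3-[(2S)-7-(benzyloxy)-2-[4-(benzyloxy)phenyl]-5-hydroxy-4-oxochroman-8-yl]-2-[3,4-bis(benzyloxy)phenyl]chroman-4-one | O=C1C[C@@H](c2ccc(OCc3ccccc3)cc2)Oc2c1c(O)cc(OCc1ccccc1)c2[C@H]1C(=O)c2c(OCc3ccccc3)cc(OCc3ccccc3)cc2O[C@@H]1c1ccc(OCc2ccccc2)c(OCc2ccccc2)c1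
F10 | step 9 | 3,5-bis(benzyloxy)phenyl 2-[(2S)-7-(benzyloxy)-2-[4-(benzyloxy)phenyl]-5-hydroxy-4-oxochroman-8-yl]acetate | O=C1C[C@@H](c2ccc(OCc3ccccc3)cc2)Oc2c1c(O)cc(OCc1ccccc1)c2CC(=O)Oc1cc(OCc2ccccc2)cc(OCc2ccccc2)c1
F0 | step 12 | none | none
A1 | alternative 1 | (E)-2-[2-(allyloxy)-4,6-bis(benzyloxy)phenyl]-3-[3,4-bis(benzyloxy)phenyl]-1-(2,4,6-trihydroxyphenyl)prop-2-en-1-one | Oc1cc(O)cc(O)c1C(=O)/C(=C/c1ccc(OCc2ccccc2)c(OCc2ccccc2)c1)c1c(OCC=C)cc(OCc2ccccc2)cc1OCc1ccccc1
A2 | alternative 1 | 6-{(3E)-3-[2-(allyloxy)-4,6-bis(benzyloxy)phenyl]-4-[3,4-bis(benzyloxy)phenyl]-2-oxobut-3-en-1-yl}-4-hydroxy-2H-pyran-2-one | O=C1C=C(O)C=C(CC(=O)/C(=C/c2ccc(OCc3ccccc3)c(OCc3ccccc3)c2)c2c(OCC=C)cc(OCc3ccccc3)cc2OCc2ccccc2)O1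
A3 | alternative 2 | (2R,3S)-2-[3,4-bis(benzyloxy)phenyl]-3-[2-(tert-butyldimethylsilyloxy)-4,6-bis(benzyloxy)phenyl]-2,3-dihydro-4H-pyran-4-one | CC(C)(C)[Si](C)(C)Oc1cc(OCc2ccccc2)cc(OCc2ccccc2)c1[C@@H]1C(=O)C=CO[C@H]1c1ccc(OCc2ccccc2)c(OCc2ccccc2)c1
A4 | alternative 2 | (1E,3Z)-4-[2-(tert-butyldimethylsilyloxy)-4,6-bis(benzyloxy)phenyl]-1-methoxy-3-(trimethylsilyloxy)buta-1,3-diene | CO/C=C/C(O[Si](C)(C)C)=C/c1c(O[Si](C)(C)C(C)(C)C)cc(OCc2ccccc2)cc1OCc1ccccc1
A5 | alternative 3 | 4-[(2S)-5,7-bis(benzyloxy)-8-[(2R,3S)-5,7-bis(benzyloxy)-2-[3,4-bis(benzyloxy)phenyl]-4-oxochroman-3-yl]-4-oxochroman-2-yl]phenyl acetate | O=C1C[C@@H](c2ccc(OC(C)=O)cc2)Oc2c1c(OCc1ccccc1)cc(OCc1ccccc1)c2[C@@H]1C(=O)c2c(OCc3ccccc3)cc(OCc3ccccc3)cc2O[C@H]1c1ccc(OCc2ccccc2)c(OCc2ccccc2)c1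
A6 | alternative 3 | (3S)-3-(4-acetoxyphenyl)-3-{3,5-bis(benzyloxy)-2-[(2R,3S)-5,7-bis(benzyloxy)-2-[3,4-bis(benzyloxy)phenyl]-4-oxochroman-3-yl]phenoxy}propanoic acid | OC(=O)C[C@@H](c1ccc(OC(C)=O)cc1)Oc1cc(OCc2ccccc2)cc(OCc2ccccc2)c1[C@@H]1C(=O)c2c(OCc3ccccc3)cc(OCc3ccccc3)cc2O[C@H]1c1ccc(OCc2ccccc2)c(OCc2ccccc2)c1
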